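## Retrosynthetic overview

- The strategy rests on the benzene ring C4a–C5–C6–C7–C8–C8a of the chroman: oxygen on C5 and on C8a either side of the alkyl-bearing C4a, C6–H, and adjacent one-carbon arms on C7 and C8.
- Last disconnections: C8 aldehyde from its dioxolane, C7 ester from the alcohol and palmitoyl chloride, enone from a Weinreb amide and 2-methylprop-1-enylmagnesium bromide. The two arms are told apart electronically: DDQ should oxidise only the C8 benzylic silyl ether (ortho to O1, para to the C5 methoxy group).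
- Pyran ring (second ring): enantioselective palladium-catalysed oxycyclisation with methoxycarbonylation of a 2-(3-methylbut-3-enyl)phenol, forming O1–C2 and the C2 stereocentre.
- Benzene ring (first ring): thermal union of a 2,3-bis(silyloxymethyl)cyclobutenone with a siloxyalkyne, forming C4a–C5, C8–C8a and C5–C6.
- Precursors: cyclobutenone from but-2-yne-1,4-diol and dichloroketene; siloxyalkyne from ethyl 4-methylpent-4-enoate by Kowalski homologation.

Key step: step 5

Remark: (S,S)-Bn-BOXAX is assumed to deliver the 2S ester in step 8, by analogy with simpler 2-(3-methylbut-3-enyl)phenols; if the sense proves opposite, the (R,R)-ligand is used.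

## Route

Step 1
Reactants: 1 but-2-yne-1,4-diol
Product: 2 1,4-bis(tert-butyldiphenylsilyloxy)but-2-yne
Conditions: t-BuPh2SiCl (2.2 equiv), imidazole, DMF, 0 °C → rt
Reagents that add atoms: tert-butyl(chloro)diphenylsilane, CC(C)(C)[Si](Cl)(c1ccccc1)c1ccccc1
Why: Imidazole-promoted silylation of both primary hydroxyls; tert-butyldiphenylsilyl is chosen because it should outlast the zinc chloride of step 2 and the weakly acidic methanol of step 8 and is cleaved by fluoride more slowly than an aryl silyl ether.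

Step 2
Reactants: 2 1,4-bis(tert-butyldiphenylsilyloxy)but-2-yne; 3 trichloroacetyl chloride
Product: 5 4,4-dichloro-2,3-bis(tert-butyldiphenylsilyloxymethyl)cyclobut-2-en-1-one, via dichloroketene 4 (not isolated)
Conditions: Zn dust (activated), Et2O–DME, slow addition of 3, rt → 35 °C
Reagents that add atoms: none
Why: Zinc dechlorinates 3 to dichloroketene, which should add to the alkyne in a thermal ketene–alkyne [2+2] cycloaddition; the alkyne is symmetric, so no regiochemical question arises, and DME ties up the zinc chloride.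

Step 3
Reactants: 5 4,4-dichloro-2,3-bis(tert-butyldiphenylsilyloxymethyl)cyclobut-2-en-1-one
Product: 6 2,3-bis(tert-butyldiphenylsilyloxymethyl)cyclobut-2-en-1-one
Conditions: Zn dust, AcOH, TMEDA, EtOH, 0 °C → rt
Reagents that add atoms: none
Why: Reductive removal of both α-chlorines by zinc in buffered acetic acid is the usual passage from 4,4-dichlorocyclobutenones to cyclobutenones and should leave the silyl ethers and the strained enone intact.

Step 4
Reactants: 7 ethyl 4-methylpent-4-enoate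
Product: 9 triisopropyl[(5-methylhex-5-en-1-yn-1-yl)oxy]silane, via lithium ynolate 8 (not isolated)
Conditions: CH2Br2, lithium 2,2,6,6-tetramethylpiperidide, THF, −78 °C; n-BuLi, −78 → 25 °C; i-Pr3SiCl, −78 → 25 °C
Reagents that add atoms: dibromomethane, BrCBr; chlorotri(propan-2-yl)silane, CC(C)[Si](Cl)(C(C)C)C(C)C
Why: Kowalski ester homologation: the dibromomethyllithium adduct of the ester is converted by bromine–lithium exchange and 1,2-shift into the lithium ynolate, whose oxygen is silylated by the bulky chlorosilane to give an isolable siloxyalkyne.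

Step 5
Reactants: 6 2,3-bis(tert-butyldiphenylsilyloxymethyl)cyclobut-2-en-1-one; 9 triisopropyl[(5-methylhex-5-en-1-yn-1-yl)oxy]silane
Product: 14 4,5-bis(tert-butyldiphenylsilyloxymethyl)-2-(3-methylbut-3-enyl)-3-(triisopropylsilyloxy)phenol, via vinylketene 10 (not isolated), via 4-vinylcyclobutenone 11 (not isolated), via dienylketene 12 (not isolated), via cyclohexadienone 13 (not isolated)
Conditions: 9 (1.2 equiv), toluene (degassed), 80 °C then 110 °C
Reagents that add atoms: none
Why: Danheiser benzannulation: thermal four-electron electrocyclic opening of 6 gives vinylketene 10, whose carbonyl carbon (future C5) is attacked by the nucleophilic, alkyl-bearing carbon of 9 (future C4a) in a ketene–alkyne [2+2] that also joins C8 to C8a and gives 4-vinylcyclobutenone 11. Ring opening of 11 gives dienylketene 12, whose isomer with the ketene and vinyl termini cis closes the benzene ring by six-electron electrocyclisation (C5–C6) to cyclohexadienone 13, which tautomerises to phenol 14. The closest known reaction type is the thermal benzannulation of cyclobutenones with trialkylsiloxyalkynes to 2-alkylresorcinol monosilyl ethers. No stereocentre is formed. The selectivity needed is the regiochemistry of the [2+2]; it is secured by the polarisation of the ynol ether, whose carbon β to oxygen bonds to the electrophilic ketene carbonyl carbon, so that the alkyl-bearing carbon ends between the two oxygenated carbons, with the free hydroxyl on C5 and the silyl ether on C8a.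

Step 6
Reactants: 14 4,5-bis(tert-butyldiphenylsilyloxymethyl)-2-(3-methylbut-3-enyl)-3-(triisopropylsilyloxy)phenol
Product: 15 [2,3-bis(tert-butyldiphenylsilyloxymethyl)-5-methoxy-6-(3-methylbut-3-enyl)phenoxy]triisopropylsilane
Conditions: MeI, K2CO3, acetone, rt → 40 °C
Reagents that add atoms: iodomethane, CI
Why: Williamson O-methylation of the only free phenol (C5–OH); the hindered aryl triisopropylsilyl ether and the alkyl silyl ethers should be inert to carbonate in acetone.

Step 7
Reactants: 15 [2,3-bis(tert-butyldiphenylsilyloxymethyl)-5-methoxy-6-(3-methylbut-3-enyl)phenoxy]triisopropylsilane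
Product: 16 5,6-bis(tert-butyldiphenylsilyloxymethyl)-3-methoxy-2-(3-methylbut-3-enyl)phenol
Conditions: Bu4NF (1.05 equiv), THF, −20 → 0 °C
Reagents that add atoms: none
Why: Fluoride cleaves an aryl silyl ether much faster than primary alkyl tert-butyldiphenylsilyl ethers because phenoxide is the better leaving group, so the C8a phenol should be freed selectively at low temperature.

Step 8
Reactants: 16 5,6-bis(tert-butyldiphenylsilyloxymethyl)-3-methoxy-2-(3-methylbut-3-enyl)phenol
Product: 17 methyl 2-[(2S)-7,8-bis(tert-butyldiphenylsilyloxymethyl)-5-methoxy-2-methyl-3,4-dihydro-2H-chromen-2-yl]acetate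
Conditions: Pd(OCOCF3)2 (5 mol%), (S,S)-Bn-BOXAX [2,2'-bis((4S)-4-benzyl-4,5-dihydrooxazol-2-yl)-1,1'-binaphthyl, S axis] (20 mol%), p-benzoquinone (4 equiv), CO (1 atm), MeOH, rt
Reagents that add atoms: carbon monoxide, [C-]#[O+]; methanol, CO
Why: Enantioselective domino Wacker oxypalladation/carbonylation/methanolysis: the C8a phenol adds 6-exo to the palladium-bound 1,1-disubstituted alkene to form O1–C2, the palladium–carbon bond so formed has no β-hydrogen and therefore inserts CO and is methanolysed, and the chiral bis(oxazoline) ligand selects the alkene face and so sets C2 as S.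

Step 9
Reactants: 17 methyl 2-[(2S)-7,8-bis(tert-butyldiphenylsilyloxymethyl)-5-methoxy-2-methyl-3,4-dihydro-2H-chromen-2-yl]acetate
Product: 18 methyl 2-[(2S)-7-(tert-butyldiphenylsilyloxymethyl)-8-formyl-5-methoxy-2-methyl-3,4-dihydro-2H-chromen-2-yl]acetate
Conditions: DDQ (1.3 equiv), CH2Cl2–pH 7 phosphate buffer, 0 °C → rt
Reagents that add atoms: none
Why: DDQ oxidation of an electron-rich benzylic ether: hydride should be abstracted only from the C8 methylene, which is ortho to O1 and para to the C5 methoxy group, and water takes the silyl group as silanol to leave the aldehyde, whereas the C7 methylene is meta to both oxygens and its silyl ether should survive.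

Step 10
Reactants: 18 methyl 2-[(2S)-7-(tert-butyldiphenylsilyloxymethyl)-8-formyl-5-methoxy-2-methyl-3,4-dihydro-2H-chromen-2-yl]acetate
Product: 19 methyl 2-[(2S)-7-(tert-butyldiphenylsilyloxymethyl)-8-(1,3-dioxolan-2-yl)-5-methoxy-2-methyl-3,4-dihydro-2H-chromen-2-yl]acetate
Conditions: Me3SiOCH2CH2OSiMe3, Me3SiOTf (cat.), CH2Cl2, −78 → −20 °C
Reagents that add atoms: 1,2-bis(trimethylsilyloxy)ethane, C[Si](C)(C)OCCO[Si](C)(C)C
Why: Noyori acetalisation under aprotic conditions should convert the hindered aryl aldehyde to its dioxolane without touching the silyl ether or the ester; the acetal shields the aldehyde from the organomagnesium steps and later keeps it from closing onto the neighbouring C7 alcohol.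

Step 11
Reactants: 19 methyl 2-[(2S)-7-(tert-butyldiphenylsilyloxymethyl)-8-(1,3-dioxolan-2-yl)-5-methoxy-2-methyl-3,4-dihydro-2H-chromen-2-yl]acetate
Product: 20 2-[(2S)-7-(tert-butyldiphenylsilyloxymethyl)-8-(1,3-dioxolan-2-yl)-5-methoxy-2-methyl-3,4-dihydro-2H-chromen-2-yl]-N-methoxy-N-methylacetamide
Conditions: MeNH(OMe)·HCl, i-PrMgCl, THF, −20 → 0 °C
Reagents that add atoms: N,O-dimethylhydroxylamine hydrochloride, CNOC.Cl
Why: Weinreb amide formation: the chloromagnesium amide made in the flask adds to the methyl ester faster than the ester is enolised, so the β-aryloxy ester should not open by elimination and C2 is untouched.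

Step 12
Reactants: 20 2-[(2S)-7-(tert-butyldiphenylsilyloxymethyl)-8-(1,3-dioxolan-2-yl)-5-methoxy-2-methyl-3,4-dihydro-2H-chromen-2-yl]-N-methoxy-N-methylacetamide
Product: 21 2-[(2S)-8-(1,3-dioxolan-2-yl)-7-(hydroxymethyl)-5-methoxy-2-methyl-3,4-dihydro-2H-chromen-2-yl]-N-methoxy-N-methylacetamide
Conditions: Bu4NF (1.5 equiv), THF, 0 °C → rt
Reagents that add atoms: none
Why: Fluoride cleavage of the primary silyl ether is placed at the amide stage, before any base-sensitive β-aryloxy ketone exists; acetal and amide are stable to fluoride.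

Step 13
Reactants: 21 2-[(2S)-8-(1,3-dioxolan-2-yl)-7-(hydroxymethyl)-5-methoxy-2-methyl-3,4-dihydro-2H-chromen-2-yl]-N-methoxy-N-methylacetamide; 22 2-methylprop-1-enylmagnesium bromide
Product: 24 1-[(2S)-8-(1,3-dioxolan-2-yl)-7-(hydroxymethyl)-5-methoxy-2-methyl-3,4-dihydro-2H-chromen-2-yl]-4-methylpent-3-en-2-one, via magnesium hemiaminal 23 (not isolated)
Conditions: 22 (3 equiv), THF, −20 → 0 °C; cold aq NH4Cl
Reagents that add atoms: none
Why: Weinreb ketone synthesis: after deprotonation of the alcohol the alkenyl Grignard reagent adds once to give the chelated magnesium hemiaminal, which should persist until the buffered quench and then release the β,β-dimethyl enone.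

Step 14
Reactants: 24 1-[(2S)-8-(1,3-dioxolan-2-yl)-7-(hydroxymethyl)-5-methoxy-2-methyl-3,4-dihydro-2H-chromen-2-yl]-4-methylpent-3-en-2-one; 25 hexadecanoyl chloride
Product: 26 [(2S)-8-(1,3-dioxolan-2-yl)-5-methoxy-2-methyl-2-(4-methyl-2-oxopent-3-enyl)-3,4-dihydro-2H-chromen-7-yl]methyl hexadecanoate
Conditions: Et3N, DMAP (cat.), CH2Cl2, 0 °C
Reagents that add atoms: none
Why: DMAP-catalysed acylation of the only free hydroxyl (the C7 alcohol) under mild base at low temperature, where the β-aryloxy ketone should not open by retro-oxa-Michael reaction.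

Step 15
Reactants: 26 [(2S)-8-(1,3-dioxolan-2-yl)-5-methoxy-2-methyl-2-(4-methyl-2-oxopent-3-enyl)-3,4-dihydro-2H-chromen-7-yl]methyl hexadecanoate
Product: 27 [(2S)-8-formyl-5-methoxy-2-methyl-2-(4-methyl-2-oxopent-3-enyl)-3,4-dihydro-2H-chromen-7-yl]methyl hexadecanoate
Conditions: AcOH–THF–H2O (3:1:1), rt
Reagents that add atoms: water, O
Why: Mild acid hydrolysis of the electron-rich aryl dioxolane should release the C8 aldehyde, while the benzylic palmitate, the enone and the chroman ether are stable to aqueous acetic acid.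

## Compound list

1 | but-2-yne-1,4-diol | OCC#CCO | starting material
2 | 1,4-bis(tert-butyldiphenylsilyloxy)but-2-yne | CC(C)(C)[Si](c1ccccc1)(c1ccccc1)OCC#CCO[Si](c1ccccc1)(c1ccccc1)C(C)(C)C | intermediate
3 | trichloroacetyl chloride | O=C(Cl)C(Cl)(Cl)Cl | starting material
4 | dichloroketene | O=C=C(Cl)Cl | intermediate
5 | 4,4-dichloro-2,3-bis(tert-butyldiphenylsilyloxymethyl)cyclobut-2-en-1-one | O=C1C(CO[Si](c2ccccc2)(c2ccccc2)C(C)(C)C)=C(CO[Si](c2ccccc2)(c2ccccc2)C(C)(C)C)C1(Cl)Cl | intermediate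
6 | 2,3-bis(tert-butyldiphenylsilyloxymethyl)cyclobut-2-en-1-one | O=C1CC(CO[Si](c2ccccc2)(c2ccccc2)C(C)(C)C)=C1CO[Si](c2ccccc2)(c2ccccc2)C(C)(C)C | intermediate
7 | ethyl 4-methylpent-4-enoate | C=C(C)CCC(=O)OCC | starting material
8 | lithium 5-methylhex-5-en-1-yn-1-olate | [Li+].[O-]C#CCCC(C)=C | intermediate
9 | triisopropyl[(5-methylhex-5-en-1-yn-1-yl)oxy]silane | C=C(C)CCC#CO[Si](C(C)C)(C(C)C)C(C)C | intermediate
10 | 2,3-bis(tert-butyldiphenylsilyloxymethyl)buta-1,3-dien-1-one (vinylketene) | C=C(CO[Si](c1ccccc1)(c1ccccc1)C(C)(C)C)C(=C=O)CO[Si](c1ccccc1)(c1ccccc1)C(C)(C)C | intermediate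
11 | 4-(tert-butyldiphenylsilyloxymethyl)-4-[3-(tert-butyldiphenylsilyloxy)prop-1-en-2-yl]-2-(3-methylbut-3-enyl)-3-(triisopropylsilyloxy)cyclobut-2-en-1-one (racemic) | O=C1C(CCC(C)=C)=C(O[Si](C(C)C)(C(C)C)C(C)C)C1(CO[Si](c2ccccc2)(c2ccccc2)C(C)(C)C)C(=C)CO[Si](c2ccccc2)(c2ccccc2)C(C)(C)C | intermediate
12 | (3Z)-4,5-bis(tert-butyldiphenylsilyloxymethyl)-2-(3-methylbut-3-enyl)-3-(triisopropylsilyloxy)hexa-1,3,5-trien-1-one | O=C=C(CCC(C)=C)/C(O[Si](C(C)C)(C(C)C)C(C)C)=C(\C(=C)CO[Si](c1ccccc1)(c1ccccc1)C(C)(C)C)CO[Si](c1ccccc1)(c1ccccc1)C(C)(C)C | intermediate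
13 | 4,5-bis(tert-butyldiphenylsilyloxymethyl)-2-(3-methylbut-3-enyl)-3-(triisopropylsilyloxy)cyclohexa-2,4-dien-1-one | O=C1CC(CO[Si](c2ccccc2)(c2ccccc2)C(C)(C)C)=C(CO[Si](c2ccccc2)(c2ccccc2)C(C)(C)C)C(O[Si](C(C)C)(C(C)C)C(C)C)=C1CCC(C)=C | intermediate
14 | 4,5-bis(tert-butyldiphenylsilyloxymethyl)-2-(3-methylbut-3-enyl)-3-(triisopropylsilyloxy)phenol | C=C(C)CCc1c(O)cc(CO[Si](c2ccccc2)(c2ccccc2)C(C)(C)C)c(CO[Si](c2ccccc2)(c2ccccc2)C(C)(C)C)c1O[Si](C(C)C)(C(C)C)C(C)C | intermediate
15 | [2,3-bis(tert-butyldiphenylsilyloxymethyl)-5-methoxy-6-(3-methylbut-3-enyl)phenoxy]triisopropylsilane | C=C(C)CCc1c(OC)cc(CO[Si](c2ccccc2)(c2ccccc2)C(C)(C)C)c(CO[Si](c2ccccc2)(c2ccccc2)C(C)(C)C)c1O[Si](C(C)C)(C(C)C)C(C)C | intermediate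
16 | 5,6-bis(tert-butyldiphenylsilyloxymethyl)-3-methoxy-2-(3-methylbut-3-enyl)phenol | C=C(C)CCc1c(OC)cc(CO[Si](c2ccccc2)(c2ccccc2)C(C)(C)C)c(CO[Si](c2ccccc2)(c2ccccc2)C(C)(C)C)c1O | intermediate
17 | methyl 2-[(2S)-7,8-bis(tert-butyldiphenylsilyloxymethyl)-5-methoxy-2-methyl-3,4-dihydro-2H-chromen-2-yl]acetate | CC(C)(C)[Si](c3ccccc3)(c3ccccc3)OCc1cc(OC)c2c(c1CO[Si](c3ccccc3)(c3ccccc3)C(C)(C)C)O[C@](C)(CC(=O)OC)CC2 | intermediate
18 | methyl 2-[(2S)-7-(tert-butyldiphenylsilyloxymethyl)-8-formyl-5-methoxy-2-methyl-3,4-dihydro-2H-chromen-2-yl]acetate | CC(C)(C)[Si](c3ccccc3)(c3ccccc3)OCc1cc(OC)c2c(c1C=O)O[C@](C)(CC(=O)OC)CC2 | intermediate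
19 | methyl 2-[(2S)-7-(tert-butyldiphenylsilyloxymethyl)-8-(1,3-dioxolan-2-yl)-5-methoxy-2-methyl-3,4-dihydro-2H-chromen-2-yl]acetate | CC(C)(C)[Si](c3ccccc3)(c3ccccc3)OCc1cc(OC)c2c(c1C4OCCO4)O[C@](C)(CC(=O)OC)CC2 | intermediate
20 | 2-[(2S)-7-(tert-butyldiphenylsilyloxymethyl)-8-(1,3-dioxolan-2-yl)-5-methoxy-2-methyl-3,4-dihydro-2H-chromen-2-yl]-N-methoxy-N-methylacetamide | CC(C)(C)[Si](c3ccccc3)(c3ccccc3)OCc1cc(OC)c2c(c1C4OCCO4)O[C@](C)(CC(=O)N(C)OC)CC2 | intermediate
21 | 2-[(2S)-8-(1,3-dioxolan-2-yl)-7-(hydroxymethyl)-5-methoxy-2-methyl-3,4-dihydro-2H-chromen-2-yl]-N-methoxy-N-methylacetamide | OCc1cc(OC)c2c(c1C4OCCO4)O[C@](C)(CC(=O)N(C)OC)CC2 | intermediate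
22 | 2-methylprop-1-enylmagnesium bromide | CC(C)=C[Mg]Br | starting material
23 | bis(bromomagnesium) alkoxide–hemiaminal adduct of 21 and 22 (carbinol carbon of either configuration) | Br[Mg]OCc1cc(OC)c2c(c1C4OCCO4)O[C@](C)(CC(O[Mg]Br)(N(C)OC)C=C(C)C)CC2 | intermediate
24 | 1-[(2S)-8-(1,3-dioxolan-2-yl)-7-(hydroxymethyl)-5-methoxy-2-methyl-3,4-dihydro-2H-chromen-2-yl]-4-methylpent-3-en-2-one | OCc1cc(OC)c2c(c1C4OCCO4)O[C@](C)(CC(=O)C=C(C)C)CC2 | intermediate
25 | hexadecanoyl chloride (palmitoyl chloride) | CCCCCCCCCCCCCCCC(=O)Cl | starting material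
26 | [(2S)-8-(1,3-dioxolan-2-yl)-5-methoxy-2-methyl-2-(4-methyl-2-oxopent-3-enyl)-3,4-dihydro-2H-chromen-7-yl]methyl hexadecanoate | CCCCCCCCCCCCCCCC(=O)OCc1cc(OC)c2c(c1C4OCCO4)O[C@](C)(CC(=O)C=C(C)C)CC2 | intermediate
27 | [(2S)-8-formyl-5-methoxy-2-methyl-2-(4-methyl-2-oxopent-3-enyl)-3,4-dihydro-2H-chromen-7-yl]methyl hexadecanoate | CCCCCCCCCCCCCCCC(=O)OCc1cc(OC)c2c(c1C=O)O[C@](C)(CC(=O)C=C(C)C)CC2 | target

## Step count and risks

Total step count: 15. Longest linear sequence: 14 steps (steps 1–3 and 5–15, from but-2-yne-1,4-diol); step 4 is the one-step side branch.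

Steps most likely to fail:

**Step 8.** Enantiofacial discrimination in the oxypalladation, and its rate, may suffer because the phenol oxygen is flanked by the bulky silyloxymethyl arm at C8, a more crowded setting than a simple ortho-alkyl phenol. The fallback replaces asymmetric catalysis by resolution. It sets out from phenol 16, which is cyclised without a chiral ligand (PdCl2(MeCN)2, p-benzoquinone, CO, MeOH) to the racemic methyl ester F1. Preparative chromatography on a chiral stationary phase should separate F1 into 17 and the (R)-configured methyl ester F2, which is set aside. The fallback comes back to the route at 17.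

**Step 9.** Hydride abstraction at the chroman C4 methylene (leading to the chromene) or further oxidation may compete with oxidation of the C8 silyloxymethyl group. The fallback tells the arms apart by steric rather than electronic means and oxidises last. It sets out from 17:
- MeNH(OMe)·HCl and i-PrMgCl should give the bis-silyl Weinreb amide F3.
- Addition of 22 through the magnesium hemiaminal F4 should give the bis-silyl enone F5.
- HF·pyridine buffered with pyridine in THF removes both silyl groups to give the diol F6.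
- Acylation with 25 and 2,4,6-collidine in CH2Cl2 at −78 °C should favour the C7 hydroxyl, which has one ortho substituent against two for C8, and give the C7 monopalmitate F7.
- MnO2 in CH2Cl2 oxidises the remaining electron-rich C8 benzylic alcohol.

The fallback comes back to the route at 27.

**Step 5.** During the heating needed to open 6, the siloxyalkyne may be lost by oxygen-to-carbon silyl shift to a silylketene or by addition of the product phenol, so that the vinylketene is not intercepted. The fallback generates the vinylketene in the cold by dehydrochlorination instead of by electrocyclic opening. It sets out from 6, which is heated in aqueous dioxane so that ketene 10 is trapped by water as 2,3-bis(tert-butyldiphenylsilyloxymethyl)but-3-enoic acid F8. Oxalyl chloride with catalytic DMF converts F8 into the acid chloride F9. Slow addition of Et3N to F9 and 9 in CH2Cl2 at 0–25 °C regenerates 10 in the presence of the alkyne; the [2+2] should give 11 at room temperature. Once the alkyne is consumed, the solution is warmed to 80 °C, where 11 opens to 12 and closes through 13 to the phenol. The fallback comes back to the route at 14.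

Further compounds
F1 | step 8 | methyl 2-[7,8-bis(tert-butyldiphenylsilyloxymethyl)-5-methoxy-2-methyl-3,4-dihydro-2H-chromen-2-yl]acetate (racemic) | CC(C)(C)[Si](c3ccccc3)(c3ccccc3)OCc1cc(OC)c2c(c1CO[Si](c3ccccc3)(c3ccccc3)C(C)(C)C)OC(C)(CC(=O)OC)CC2
F2 | step 8 | methyl 2-[(2R)-7,8-bis(tert-butyldiphenylsilyloxymethyl)-5-methoxy-2-methyl-3,4-dihydro-2H-chromen-2-yl]acetate | CC(C)(C)[Si](c3ccccc3)(c3ccccc3)OCc1cc(OC)c2c(c1CO[Si](c3ccccc3)(c3ccccc3)C(C)(C)C)O[C@@](C)(CC(=O)OC)CC2
F3 | step 9 | 2-[(2S)-7,8-bis(tert-butyldiphenylsilyloxymethyl)-5-methoxy-2-methyl-3,4-dihydro-2H-chromen-2-yl]-N-methoxy-N-methylacetamide | CC(C)(C)[Si](c3ccccc3)(c3ccccc3)OCc1cc(OC)c2c(c1CO[Si](c3ccccc3)(c3ccccc3)C(C)(C)C)O[C@](C)(CC(=O)N(C)OC)CC2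
F4 | step 9 | bromomagnesium hemiaminal adduct of F3 and 22 | CC(C)(C)[Si](c3ccccc3)(c3ccccc3)OCc1cc(OC)c2c(c1CO[Si](c3ccccc3)(c3ccccc3)C(C)(C)C)O[C@](C)(CC(O[Mg]Br)(N(C)OC)C=C(C)C)CC2
F5 | step 9 | 1-[(2S)-7,8-bis(tert-butyldiphenylsilyloxymethyl)-5-methoxy-2-methyl-3,4-dihydro-2H-chromen-2-yl]-4-methylpent-3-en-2-one | CC(C)(C)[Si](c3ccccc3)(c3ccccc3)OCc1cc(OC)c2c(c1CO[Si](c3ccccc3)(c3ccccc3)C(C)(C)C)O[C@](C)(CC(=O)C=C(C)C)CC2
F6 | step 9 | 1-[(2S)-7,8-bis(hydroxymethyl)-5-methoxy-2-methyl-3,4-dihydro-2H-chromen-2-yl]-4-methylpent-3-en-2-one | OCc1cc(OC)c2c(c1CO)O[C@](C)(CC(=O)C=C(C)C)CC2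
F7 | step 9 | [(2S)-8-(hydroxymethyl)-5-methoxy-2-methyl-2-(4-methyl-2-oxopent-3-enyl)-3,4-dihydro-2H-chromen-7-yl]methyl hexadecanoate | CCCCCCCCCCCCCCCC(=O)OCc1cc(OC)c2c(c1CO)O[C@](C)(CC(=O)C=C(C)C)CC2
F8 | step 5 | 2,3-bis(tert-butyldiphenylsilyloxymethyl)but-3-enoic acid (racemic) | C=C(CO[Si](c1ccccc1)(c1ccccc1)C(C)(C)C)C(CO[Si](c1ccccc1)(c1ccccc1)C(C)(C)C)C(=O)O
F9 | step 5 | 2,3-bis(tert-butyldiphenylsilyloxymethyl)but-3-enoyl chloride (racemic) | C=C(CO[Si](c1ccccc1)(c1ccccc1)C(C)(C)C)C(CO[Si](c1ccccc1)(c1ccccc1)C(C)(C)C)C(=O)Cl
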